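Ring B is read as a masked cyclohexane-1,3-dione (isochromene numbering). C8 (the ketone) and C4a (the enone β-carbon that carries the ring A diene) are 1,3 across C8a, so C5 and C8a are the α and α′ carbons of a ketone at C4a. The key step joins a protected 4-hydroxybutan-2-one (C5, C4a, C8a, C1) and an enantiopure 2-alkoxy-2-methyl-3-oxopropanoate (C6, C7, C8) in one flask. A chelation-controlled aldol addition makes C5–C6 and sets C6; a Dieckmann-type Claisen closure makes C8–C8a. Enol triflation at C4a, Sonogashira coupling and a 6-endo oxa-Michael closure then build ring A; the hindered benzoate is attached last but one.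

Key step: step 6

Remark: atoms are numbered as in the target (C1, O2, C3, C4, C4a, C5–C8, C8a) in every intermediate. PMB = 4-methoxybenzyl, TES = triethylsilyl, TIPS = triisopropylsilyl, Tf = trifluoromethanesulfonyl, DTBMP = 2,6-di-tert-butyl-4-methylpyridine.
Assumption: methyl (S)-2-methylglycidate (1) is taken as a purchasable, enantiopure building block; it supplies C7, whose configuration is never touched afterwards.

Step 1
Reactants: 1 methyl (2S)-2-methyloxirane-2-carboxylate
Product: 2 methyl (2S)-2,3-dihydroxy-2-methylpropanoate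
Conditions: HClO4 (cat.), THF/H2O, 0 °C → rt
Reagents that add atoms: water, O
Why: Acid-catalysed epoxide hydrolysis in which water attacks the unsubstituted carbon (the tertiary carbon is deactivated towards ionisation by the ester), so the C–O bond at the quaternary centre (future C7) is untouched and its configuration is retained.

Step 2
Reactants: 2 methyl (2S)-2,3-dihydroxy-2-methylpropanoate
Product: 3 methyl (4S)-2-(4-methoxyphenyl)-4-methyl-1,3-dioxolane-4-carboxylate (both epimers at the acetal carbon)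
Conditions: 4-MeOC6H4CH(OMe)2, PPTS (cat.), CH2Cl2, rt
Reagents that add atoms: 4-methoxybenzaldehyde dimethyl acetal, COC(OC)c1ccc(OC)cc1
Why: Acid-catalysed transacetalisation of the 1,2-diol gives the five-membered p-methoxybenzylidene acetal, whose new acetal centre is inconsequential because it is destroyed in step 3.

Step 3
Reactants: 3 methyl (4S)-2-(4-methoxyphenyl)-4-methyl-1,3-dioxolane-4-carboxylate
Product: 4 methyl (2S)-3-hydroxy-2-[(4-methoxybenzyl)oxy]-2-methylpropanoate
Conditions: BH3·THF, TMSOTf (cat.), CH2Cl2, 0 °C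
Reagents that add atoms: none
Why: Regioselective reductive acetal opening in which the Lewis acid binds the less hindered and more basic primary oxygen, that C–O bond breaks, and hydride reduces the oxocarbenium ion on the tertiary oxygen, which leaves the PMB ether on the tertiary oxygen and a free primary alcohol while the ester is reduced far more slowly.

Step 4
Reactants: 4 methyl (2S)-3-hydroxy-2-[(4-methoxybenzyl)oxy]-2-methylpropanoate
Product: 5 methyl (2S)-2-[(4-methoxybenzyl)oxy]-2-methyl-3-oxopropanoate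
Conditions: TEMPO (cat.), PhI(OAc)2, CH2Cl2, rt
Reagents that add atoms: none
Why: Oxoammonium oxidation of the primary alcohol stops at the aldehyde, which has no α-hydrogen and therefore cannot epimerise.

Step 5
Reactants: 6 but-3-en-2-one; 7 (4-methoxyphenyl)methanol
Product: 8 4-[(4-methoxybenzyl)oxy]butan-2-one
Conditions: PMe3 (5 mol %), THF, rt
Reagents that add atoms: none
Why: Phosphine-catalysed oxa-Michael addition of the alcohol to the enone gives the β-alkoxy ketone under neutral conditions.

Step 6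
Reactants: 8 4-[(4-methoxybenzyl)oxy]butan-2-one; 5 methyl (2S)-2-[(4-methoxybenzyl)oxy]-2-methyl-3-oxopropanoate
Product: 10 (5R,6S)-3,5-dihydroxy-6-[(4-methoxybenzyl)oxy]-2-{[(4-methoxybenzyl)oxy]methyl}-6-methylcyclohex-2-en-1-one (enol form of the 1,3-dione), via aldol adduct 9 (not isolated)
Conditions: LDA (1.05 equiv), THF, −78 °C; then 5 pre-mixed with MgBr2·OEt2 (1.2 equiv) in CH2Cl2, −78 °C; then LDA (2.2 equiv), −78 → −20 °C; 1 M HCl
Reagents that add atoms: none
Why: The kinetic lithium enolate of 8 (deprotonation at C5) adds to the aldehyde of 5 held in a magnesium chelate (C5–C6), and a second deprotonation of aldolate 9 at the α′-methylene C8a is followed by intramolecular Claisen acylation at the C8 methyl ester (C8–C8a), so the pair behaves as a ketone α,α′-bis-enolate plus a 1,3-aldehyde-ester in a formal [3+3] annulation. The closest known reaction types are the chelation-controlled aldol addition to α-alkoxy aldehydes and the Dieckmann-type cyclisation of δ-keto esters to cyclohexane-1,3-diones. Ring B closes in the 6-(enolendo)-exo-trig mode, and deprotonation of the acidic 1,3-dione by the expelled methoxide makes the closure irreversible. C6 is the only new stereocentre and is set by chelation control: magnesium bridges the aldehyde oxygen and the C7 PMB ether and the enolate attacks the face flanked by the small C7 methyl group, anti to the ester, which should give 6R with O6 and O7 trans on the ring, while C7 is carried unchanged from 5 because it has no α-hydrogen. The step needs site selectivity in both enolisations and aldehyde-over-ester chemoselectivity: kinetic deprotonation favours the methyl group, the aldehyde is far more electrophilic than the ester, and of the two remaining α-carbons only C8a can reach C8 through a six-membered transition state. Holding O6 as its magnesium alkoxide until work-up disfavours β-elimination across C5–C6 and slows retro-aldol cleavage, and the alkyl ether on C1 is a poor leaving group from the C8a enolate.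

Step 7
Reactants: 10 (5R,6S)-3,5-dihydroxy-6-[(4-methoxybenzyl)oxy]-2-{[(4-methoxybenzyl)oxy]methyl}-6-methylcyclohex-2-en-1-one
Product: 12 (4S,5R)-4-[(4-methoxybenzyl)oxy]-2-{[(4-methoxybenzyl)oxy]methyl}-4-methyl-3-oxo-5-[(triethylsilyl)oxy]cyclohex-1-en-1-yl trifluoromethanesulfonate, via hydroxy triflate 11 (not isolated)
Conditions: PhNTf2, Et3N, DMAP (cat.), CH2Cl2, 0 °C → rt; then 2,6-lutidine, TESOTf, −78 → 0 °C
Reagents that add atoms: N-phenylbis(trifluoromethanesulfonimide), O=S(=O)(N(c1ccccc1)S(=O)(=O)C(F)(F)F)C(F)(F)F; triethylsilyl trifluoromethanesulfonate, CC[Si](CC)(CC)OS(=O)(=O)C(F)(F)F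
Why: O-Sulfonylation of the 1,3-dionate should occur at the less hindered and more electron-rich oxygen on C4a, remote from the quaternary alkoxy-bearing C7 (the site selectivity known from enol ether formation of 4,4-disubstituted cyclohexane-1,3-diones), PhNTf2 leaves the aliphatic C6 hydroxyl alone, and that hydroxyl is then silylated in the same flask.

Step 8
Reactants: 12 (4S,5R)-4-[(4-methoxybenzyl)oxy]-2-{[(4-methoxybenzyl)oxy]methyl}-4-methyl-3-oxo-5-[(triethylsilyl)oxy]cyclohex-1-en-1-yl trifluoromethanesulfonate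
Product: 13 (4S,5R)-4-hydroxy-2-(hydroxymethyl)-4-methyl-3-oxo-5-[(triethylsilyl)oxy]cyclohex-1-en-1-yl trifluoromethanesulfonate
Conditions: DDQ (3 equiv), CH2Cl2/pH 7 buffer, 0 °C → rt
Reagents that add atoms: none
Why: Oxidative cleavage of both PMB ethers (benzylic hydride abstraction and hydrolysis of the oxocarbenium ions) frees the C1 and C7 hydroxyls while the vinyl triflate and the silyl ether are inert to DDQ.

Step 9
Reactants: 14 (E)-but-2-enal
Product: 15 (E)-pent-3-en-1-yne
Conditions: TMSCHN2, LDA, THF, −78 °C → rt; product kept as a THF solution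
Reagents that add atoms: (trimethylsilyl)diazomethane, C[Si](C)(C)C=[N+]=[N-]
Why: Colvin rearrangement, in which lithiated TMS-diazomethane adds to the aldehyde, Peterson-type elimination gives an alkylidene carbene and a 1,2-hydrogen shift delivers the terminal alkyne with the E alkene untouched.

Step 10
Reactants: 13 (4S,5R)-4-hydroxy-2-(hydroxymethyl)-4-methyl-3-oxo-5-[(triethylsilyl)oxy]cyclohex-1-en-1-yl trifluoromethanesulfonate; 15 (E)-pent-3-en-1-yne
Product: 17 (6R,7S)-7-hydroxy-7-methyl-3-[(1E)-prop-1-en-1-yl]-6-[(triethylsilyl)oxy]-1,5,6,7-tetrahydro-8H-isochromen-8-one, via enynone diol 16 (not isolated)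
Conditions: PdCl2(PPh3)2 (5 mol %), CuI (10 mol %), i-Pr2NH, THF, 0 °C → rt; then DBU (0.2 equiv), rt
Reagents that add atoms: none
Why: Sonogashira coupling of the electron-poor vinyl triflate is followed by base-catalysed 6-endo-dig oxa-Michael addition of the C1 hydroxyl to C3, the δ-carbon of the C8 ynenone (attack at C4 would be an anti-Michael 5-exo closure), and protonation at C4 completes ring A, while the tertiary C7 hydroxyl cannot reach the alkyne.

Step 11
Reactants: 18 2,4-dihydroxy-6-methylbenzaldehyde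
Product: 19 2-hydroxy-6-methyl-4-[(triisopropylsilyl)oxy]benzaldehyde
Conditions: TIPSCl (1.05 equiv), imidazole, CH2Cl2, 0 °C
Reagents that add atoms: chlorotriisopropylsilane, CC(C)[Si](Cl)(C(C)C)C(C)C
Why: Silylation should occur at the 4-hydroxyl because the 2-hydroxyl is deactivated by its hydrogen bond to the formyl group.

Step 12
Reactants: 19 2-hydroxy-6-methyl-4-[(triisopropylsilyl)oxy]benzaldehyde
Product: 20 2-methoxy-6-methyl-4-[(triisopropylsilyl)oxy]benzaldehyde
Conditions: MeI, Ag2O, MeCN, rt, dark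
Reagents that add atoms: iodomethane, CI
Why: O-Methylation of the remaining phenol under non-basic conditions that leave the aryl silyl ether in place.

Step 13
Reactants: 20 2-methoxy-6-methyl-4-[(triisopropylsilyl)oxy]benzaldehyde
Product: 21 2-methoxy-6-methyl-4-[(triisopropylsilyl)oxy]benzoic acid
Conditions: NaClO2, NaH2PO4, 2-methyl-2-butene, t-BuOH/H2O, 0 °C → rt
Reagents that add atoms: sodium chlorite, [Na+].[O-]Cl=O
Why: Pinnick oxidation converts the aldehyde into the acid, and the alkene scavenger removes HOCl so the electron-rich ring is not chlorinated.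

Step 14
Reactants: 21 2-methoxy-6-methyl-4-[(triisopropylsilyl)oxy]benzoic acid; 17 (6R,7S)-7-hydroxy-7-methyl-3-[(1E)-prop-1-en-1-yl]-6-[(triethylsilyl)oxy]-1,5,6,7-tetrahydro-8H-isochromen-8-one
Product: 23 (6R,7S)-7-methyl-8-oxo-3-[(1E)-prop-1-en-1-yl]-6-[(triethylsilyl)oxy]-5,6,7,8-tetrahydro-1H-isochromen-7-yl 2-methoxy-6-methyl-4-[(triisopropylsilyl)oxy]benzoate, via acid chloride 22 (not isolated)
Conditions: (COCl)2, DMF (cat.), CH2Cl2, 0 °C → rt, evaporate; then 17, AgOTf, DTBMP, CH2Cl2, −40 → 0 °C
Reagents that add atoms: none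
Why: The 2,6-disubstituted, electron-rich aroyl chloride is ionised by AgOTf to an aroyl triflate/acylium species whose linear electrophilic carbon is not shielded by the ortho groups and can be captured by the hindered tertiary C7 hydroxyl (esterification of hindered aromatic acids through acylium ions), the hindered pyridine buffers the acid, and the only other hydroxyl (C6) is silylated.

Step 15
Reactants: 23 (6R,7S)-7-methyl-8-oxo-3-[(1E)-prop-1-en-1-yl]-6-[(triethylsilyl)oxy]-5,6,7,8-tetrahydro-1H-isochromen-7-yl 2-methoxy-6-methyl-4-[(triisopropylsilyl)oxy]benzoate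
Product: 24 (6R,7S)-6-hydroxy-7-methyl-8-oxo-3-[(1E)-prop-1-en-1-yl]-5,6,7,8-tetrahydro-1H-isochromen-7-yl 4-hydroxy-2-methoxy-6-methylbenzoate
Conditions: TBAF, AcOH (1:1), THF, 0 °C → rt
Reagents that add atoms: none
Why: Buffered fluoride cleaves the secondary TES ether and the aryl TIPS ether, and the buffering together with the shielding of the 2,6-disubstituted benzoate should prevent acyl migration from O7 to O6 and base-induced retro-aldol opening of ring B.

Compound list
1 | methyl (2S)-2-methyloxirane-2-carboxylate | COC(=O)[C@]1(C)CO1 | starting material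
2 | methyl (2S)-2,3-dihydroxy-2-methylpropanoate | COC(=O)[C@@](C)(O)CO | intermediate
3 | methyl (4S)-2-(4-methoxyphenyl)-4-methyl-1,3-dioxolane-4-carboxylate (both acetal epimers) | COC(=O)[C@]1(C)COC(c2ccc(OC)cc2)O1 | intermediate
4 | methyl (2S)-3-hydroxy-2-[(4-methoxybenzyl)oxy]-2-methylpropanoate | COC(=O)[C@@](C)(OCc1ccc(OC)cc1)CO | intermediate
5 | methyl (2S)-2-[(4-methoxybenzyl)oxy]-2-methyl-3-oxopropanoate | COC(=O)[C@@](C)(OCc1ccc(OC)cc1)C=O | intermediate
6 | but-3-en-2-one | CC(=O)C=C | starting material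
7 | (4-methoxyphenyl)methanol | COc1ccc(CO)cc1 | starting material
8 | 4-[(4-methoxybenzyl)oxy]butan-2-one | CC(=O)CCOCc1ccc(OC)cc1 | intermediate
9 | methyl (2S,3R)-3-hydroxy-2,7-bis[(4-methoxybenzyl)oxy]-2-methyl-5-oxoheptanoate (aldol adduct, present as its magnesium alkoxide) | COC(=O)[C@@](C)(OCc1ccc(OC)cc1)[C@H](O)CC(=O)CCOCc1ccc(OC)cc1 | intermediate
10 | (5R,6S)-3,5-dihydroxy-6-[(4-methoxybenzyl)oxy]-2-{[(4-methoxybenzyl)oxy]methyl}-6-methylcyclohex-2-en-1-one (enol form of the 1,3-dione) | OC1=C(COCc2ccc(OC)cc2)C(=O)[C@@](C)(OCc2ccc(OC)cc2)[C@H](O)C1 | intermediate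
11 | (4S,5R)-5-hydroxy-4-[(4-methoxybenzyl)oxy]-2-{[(4-methoxybenzyl)oxy]methyl}-4-methyl-3-oxocyclohex-1-en-1-yl trifluoromethanesulfonate | O=S(=O)(OC1=C(COCc2ccc(OC)cc2)C(=O)[C@@](C)(OCc2ccc(OC)cc2)[C@H](O)C1)C(F)(F)F | intermediate
12 | (4S,5R)-4-[(4-methoxybenzyl)oxy]-2-{[(4-methoxybenzyl)oxy]methyl}-4-methyl-3-oxo-5-[(triethylsilyl)oxy]cyclohex-1-en-1-yl trifluoromethanesulfonate | O=S(=O)(OC1=C(COCc2ccc(OC)cc2)C(=O)[C@@](C)(OCc2ccc(OC)cc2)[C@H](O[Si](CC)(CC)CC)C1)C(F)(F)F | intermediate
13 | (4S,5R)-4-hydroxy-2-(hydroxymethyl)-4-methyl-3-oxo-5-[(triethylsilyl)oxy]cyclohex-1-en-1-yl trifluoromethanesulfonate | O=S(=O)(OC1=C(CO)C(=O)[C@@](C)(O)[C@H](O[Si](CC)(CC)CC)C1)C(F)(F)F | intermediate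
14 | (E)-but-2-enal | C/C=C/C=O | starting material
15 | (E)-pent-3-en-1-yne | C/C=C/C#C | intermediate
16 | (5R,6S)-6-hydroxy-2-(hydroxymethyl)-6-methyl-3-[(3E)-pent-3-en-1-yn-1-yl]-5-[(triethylsilyl)oxy]cyclohex-2-en-1-one | C/C=C/C#CC1=C(CO)C(=O)[C@@](C)(O)[C@H](O[Si](CC)(CC)CC)C1 | intermediate
17 | (6R,7S)-7-hydroxy-7-methyl-3-[(1E)-prop-1-en-1-yl]-6-[(triethylsilyl)oxy]-1,5,6,7-tetrahydro-8H-isochromen-8-one | C/C=C/C1=CC2=C(CO1)C(=O)[C@@](C)(O)[C@H](O[Si](CC)(CC)CC)C2 | intermediate
18 | 2,4-dihydroxy-6-methylbenzaldehyde | Cc1cc(O)cc(O)c1C=O | starting material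
19 | 2-hydroxy-6-methyl-4-[(triisopropylsilyl)oxy]benzaldehyde | Cc1cc(O[Si](C(C)C)(C(C)C)C(C)C)cc(O)c1C=O | intermediate
20 | 2-methoxy-6-methyl-4-[(triisopropylsilyl)oxy]benzaldehyde | COc1cc(O[Si](C(C)C)(C(C)C)C(C)C)cc(C)c1C=O | intermediate
21 | 2-methoxy-6-methyl-4-[(triisopropylsilyl)oxy]benzoic acid | COc1cc(O[Si](C(C)C)(C(C)C)C(C)C)cc(C)c1C(=O)O | intermediate
22 | 2-methoxy-6-methyl-4-[(triisopropylsilyl)oxy]benzoyl chloride | COc1cc(O[Si](C(C)C)(C(C)C)C(C)C)cc(C)c1C(Cl)=O | intermediate
23 | (6R,7S)-7-methyl-8-oxo-3-[(1E)-prop-1-en-1-yl]-6-[(triethylsilyl)oxy]-5,6,7,8-tetrahydro-1H-isochromen-7-yl 2-methoxy-6-methyl-4-[(triisopropylsilyl)oxy]benzoate | C/C=C/C1=CC2=C(CO1)C(=O)[C@@](C)(OC(=O)c1c(C)cc(O[Si](C(C)C)(C(C)C)C(C)C)cc1OC)[C@H](O[Si](CC)(CC)CC)C2 | intermediate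
24 | (6R,7S)-6-hydroxy-7-methyl-8-oxo-3-[(1E)-prop-1-en-1-yl]-5,6,7,8-tetrahydro-1H-isochromen-7-yl 4-hydroxy-2-methoxy-6-methylbenzoate | C/C=C/C1=CC2=C(CO1)C(=O)[C@@](C)(OC(=O)c1c(C)cc(O)cc1OC)[C@H](O)C2 | target

Total step count: 15. Longest linear sequence: 10 steps (steps 1, 2, 3, 4, 6, 7, 8, 10, 14, 15).

Steps most likely to fail

1. Step 6. The aldolate may fragment by retro-aldol cleavage (across C5–C6 or C6–C7), or the C8a enolate may expel the C1 alkoxide, before the slower Claisen closure onto the hindered ester takes place. The aldehyde face may also be chosen poorly if chelation is incomplete. The fallback sets out from 8 (with 5) and comes back at 12; it gives up the one-flask execution and separates the two bond formations. Ketone 8 would be converted into its kinetic trimethylsilyl enol ether F1 (LDA, TMSCl, THF, −78 °C). A Mukaiyama aldol addition of F1 to aldehyde 5 pre-complexed with TiCl4 (CH2Cl2, −78 °C), the classical setting for chelation control with α-alkoxy aldehydes, should give hydroxy keto ester 9, now isolated and purified. Silylation (TESOTf, 2,6-lutidine) to the triethylsilyl ether F2 removes the alkoxide that drives retro-aldol cleavage. Kinetic deprotonation at the less hindered C8a methylene (LDA, THF, −78 → −20 °C) should then close F2 to the silylated dione F3, and triflation of F3 (PhNTf2, Et3N) returns to 12.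

2. Step 14. Acyl transfer to the hindered tertiary α-ketol may be sluggish, the acylium species may attack the electron-rich C4 of the dienol ether, and the C6 silyl ether may be lost to adventitious acid. The fallback sets out from 13 and comes back at 24; it moves the esterification to a substrate that has no dienol ether and closes ring A last. Selective silylation of the primary hydroxyl of 13 (TBSCl, imidazole, CH2Cl2, 0 °C) would give the mono-TBS ether F4. Acylation of its tertiary hydroxyl with acid chloride 22 (AgOTf, DTBMP, or through the sodium alkoxide with NaHMDS) would give the aryl ester triflate F5. Sonogashira coupling of F5 with 15 would give the enynone ester F6. Buffered TBAF would then remove all three silyl groups, and the freed C1 hydroxyl should close onto the ynenone in the 6-endo-dig mode to give 24.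

3. Step 10. The C1 hydroxyl may close in the 5-exo-dig mode (a fused furan after isomerisation), and the volatile enyne may oligomerise under the copper co-catalyst. The fallback sets out from 13 and comes back at 17; it replaces the alkyne by a ketone at C3. Commercial (E)-pent-3-en-2-one would be converted into its trimethylsilyl dienol ether F7 (TMSOTf, Et3N). Migita-type coupling of 13 with the tin enolate generated from F7 and Bu3SnF (PdCl2[P(o-tol)3]2, toluene, 80 °C) would give the keto diol F8. Acid-catalysed hemiketalisation of the C1 hydroxyl onto the C3 ketone and dehydration (PPTS, 4 Å molecular sieves, benzene) would then give 17 without any 5-exo alternative.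

Further compounds
F1 | step 6 | 4-[(4-methoxybenzyl)oxy]-2-[(trimethylsilyl)oxy]but-1-ene | C=C(O[Si](C)(C)C)CCOCc1ccc(OC)cc1
F2 | step 6 | methyl (2S,3R)-2,7-bis[(4-methoxybenzyl)oxy]-2-methyl-5-oxo-3-[(triethylsilyl)oxy]heptanoate | COC(=O)[C@@](C)(OCc1ccc(OC)cc1)[C@H](O[Si](CC)(CC)CC)CC(=O)CCOCc1ccc(OC)cc1
F3 | step 6 | (5R,6S)-3-hydroxy-6-[(4-methoxybenzyl)oxy]-2-{[(4-methoxybenzyl)oxy]methyl}-6-methyl-5-[(triethylsilyl)oxy]cyclohex-2-en-1-one | OC1=C(COCc2ccc(OC)cc2)C(=O)[C@@](C)(OCc2ccc(OC)cc2)[C@H](O[Si](CC)(CC)CC)C1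
F4 | step 14 | (4S,5R)-2-{[(tert-butyldimethylsilyl)oxy]methyl}-4-hydroxy-4-methyl-3-oxo-5-[(triethylsilyl)oxy]cyclohex-1-en-1-yl trifluoromethanesulfonate | O=S(=O)(OC1=C(CO[Si](C)(C)C(C)(C)C)C(=O)[C@@](C)(O)[C@H](O[Si](CC)(CC)CC)C1)C(F)(F)F
F5 | step 14 | (1S,6R)-3-{[(tert-butyldimethylsilyl)oxy]methyl}-1-methyl-2-oxo-6-[(triethylsilyl)oxy]-4-{[(trifluoromethyl)sulfonyl]oxy}cyclohex-3-en-1-yl 2-methoxy-6-methyl-4-[(triisopropylsilyl)oxy]benzoate | O=S(=O)(OC1=C(CO[Si](C)(C)C(C)(C)C)C(=O)[C@@](C)(OC(=O)c2c(C)cc(O[Si](C(C)C)(C(C)C)C(C)C)cc2OC)[C@H](O[Si](CC)(CC)CC)C1)C(F)(F)F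
F6 | step 14 | (1S,6R)-3-{[(tert-butyldimethylsilyl)oxy]methyl}-1-methyl-2-oxo-4-[(3E)-pent-3-en-1-yn-1-yl]-6-[(triethylsilyl)oxy]cyclohex-3-en-1-yl 2-methoxy-6-methyl-4-[(triisopropylsilyl)oxy]benzoate | C/C=C/C#CC1=C(CO[Si](C)(C)C(C)(C)C)C(=O)[C@@](C)(OC(=O)c2c(C)cc(O[Si](C(C)C)(C(C)C)C(C)C)cc2OC)[C@H](O[Si](CC)(CC)CC)C1
F7 | step 10 | (3E)-2-[(trimethylsilyl)oxy]penta-1,3-diene | C/C=C/C(=C)O[Si](C)(C)C
F8 | step 10 | (5R,6S)-6-hydroxy-2-(hydroxymethyl)-6-methyl-3-[(3E)-2-oxopent-3-en-1-yl]-5-[(triethylsilyl)oxy]cyclohex-2-en-1-one | C/C=C/C(=O)CC1=C(CO)C(=O)[C@@](C)(O)[C@H](O[Si](CC)(CC)CC)C1
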